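Readings and results are simulated from invented constants; noise was put on by code.

5 questions are put to these flasks, and the one you can bracket by hand is what share of its charge the dawn run turns into target by 12 h.

| flask | starting material | reagent | catalyst | time |
|---|---|---|---|---|
| winter | 0.300 M | 0.450 M | 0.0300 M |  |
| noon | 0.120 M | 0.270 M | 0.0300 M |  |
| midnight | 0.150 M | 0.450 M | 0.0300 M |  |
| dawn | 0.600 M | 1.40 M | 0.0300 M | 12 h |

| run | time / h | [target] / M |
|---|---|---|
| winter run | 0.43 | 0.0030 |
| winter run | 1.3 | 0.0092 |
| winter run | 2.5 | 0.0275 |
| winter run | 4.0 | 0.0556 |
| winter run | 5.7 | 0.0848 |
| winter run | 7.6 | 0.1180 |
| winter run | 9.7 | 0.1424 |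
| winter run | 12 | 0.1728 |
| noon run | 0.43 | 0 |
| noon run | 1.3 | 0.0025 |
| noon run | 2.5 | 0.0082 |
| noon run | 4.0 | 0.0159 |
| noon run | 5.7 | 0.0289 |
| noon run | 7.6 | 0.0366 |
| noon run | 9.7 | 0.0473 |
| noon run | 12 | 0.0634 |
| midnight run | 0.43 | 0 |
| midnight run | 1.3 | 0.0047 |
| midnight run | 2.5 | 0.0140 |
| midnight run | 4.0 | 0.0321 |
| midnight run | 5.7 | 0.0448 |
| midnight run | 7.6 | 0.0584 |
| midnight run | 9.7 | 0.0746 |
| midnight run | 12 | 0.0885 |

(standard deviation of a reading: 0.002 M)

- apparent order in [reagent] of the starting rate, round the charge of the winter run (the rate where two percent of its starting material have turned into target)
- apparent order in [starting material] of the starting rate, round the charge of the winter run (the rate where two percent of its starting material have turned into target) (one fixed amount of target, the same in the runs compared)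
- the noon run starts with 0.180 M less of starting material and of reagent than the winter run, and with no target. Compared where both hold the same amount of starting material, once fifteen percent of what the noon run was charged with has turned into target, is the noon run faster, slower or alike (within a tenth)?
- target in the dawn run at 12 h, as a share of the starting material charged
- which of these the readings show (an uncatalysed path runs beside / the product reacts on with the second partner / the catalyst wakes slowly / the product kills the catalyst / the second partner ties up the catalyst)

- Overall: starting material + reagent -> target, with catalyst as catalyst.
- Constant volume, constant temperature.
- The analysis sees a species whether free or bound.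
- "The second partner" is reagent.
- An order is taken over about fifteen percent of the charge, up and down.

Work in fractions of the charge, and take the logarithm of charge over starting material left. Late in a run it climbs straight: its slope is 0.0835 h⁻¹ in the winter run from 5.7 h to 12 h, and 0.0852 h⁻¹ in the midnight run, charged with half the starting material. So the tail looks pseudo-first-order in starting material, with mean constant 0.0843 h⁻¹. The noon run, on 0.270 M of reagent against 0.450 M, gives 0.0881 h⁻¹ from 7.6 h to 12 h, give or take 0.00971 h⁻¹, so within scatter the tail does not move with reagent.

The start is another matter, for the runs begin late (an induction period). Call lost time the clock reading minus the logarithm over the constant: the hours a run trails a flask working at full constant from the start. At 12 h the winter run has lost 110 min and the midnight run 85.7 min, with the same reagent; I take their mean, 97.6 min. Suppose the catalyst wakes first-order at a rate proportional to reagent. With reagent held at its charge, the sleeping share then falls exponentially, and the hours lost equal its time constant. Lost time times the reagent charged comes to 43.9 M·min; this waking product should hold at this catalyst charge and temperature. For the noon run it gives 2.71 h, and the reading gives 3.09 h, give or take 25.1 min, which agrees.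

Now bracket the dawn run, assuming the constant carries over to its richer charge. From above, a catalyst awake from the start loses nothing and gives 63.7%. From below, the dawn run has more reagent than the winter run, so I grant it at worst the winter lost time, which gives 58.3%. Tightened, the waking product gives a lost time of 31.4 min and a share of 62.0%, the figure I commit to.

The forecast reads a lag “independent of charge” and gives orders of 0.28 in reagent and 0.62 in starting material, calls the noon run alike, says the catalyst wakes slowly, and puts the dawn run at 72%, higher than the top of my bracket.

The dawn run gives 62.2%, inside the bracket, with orders 0.43 in reagent and 0.59 in starting material, the noon run slower, and the catalyst wakes slowly.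

    active catalyst + starting material → catalyst-substrate complex (2.880 L mol⁻¹ h⁻¹)
    catalyst-substrate complex + reagent → target + active catalyst (53.64 L mol⁻¹ h⁻¹)
    catalyst + reagent → active catalyst + reagent (1.364 L mol⁻¹ h⁻¹)

At 0.0843 h⁻¹, that share means a dawn lost time of 27.8 min, so a product of 38.9 M·min against the waking product of 43.9 M·min. In the noon run, at 4.0 h, with 13.2% of its charge turned into target, close to the point compared, the waking product puts the awake share at 0.771. For the winter run at 12 h the same product gives an awake share of 0.999, and the rate of the noon run over the rate of the winter run, at equal starting material, is 0.77.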